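## Retrosynthetic overview

1. Target 9 ⇒ (cation exchange, hydrogenolysis) ring B diphenylmethylene ketal 7, carrying both sulfates as Bu4N+ salts.
2. Key disconnection: the C6–O bond. C6–H of the 7-sulfate 4 becomes C6–OSO3− directly, with the sulfate oxygen handed over from trivalent iodine bound to the 5-OH.
3. 4 ⇒ the O7–S bond, made by SO3 transfer to the only reactive phenol of ketal 2.
4. 2 ⇒ luteolin 1 (bulk commercial flavone) + Ph2CCl2.
5. Ring order: rings A, B and C arrive intact in luteolin. The only ring formed is the temporary 1,3-dioxole on ring B (step 1), which is opened again in step 4.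

Assumption: the target has no stereocentre, so there is no enantiomer to select. It is delivered as the free acid drawn and carried through the route as tetrabutylammonium salts.

## Route

**Step 1**
Reactants: 1 luteolin
Product: 2 3',4'-O-(diphenylmethylene)luteolin
Conditions: Ph2CCl2 (1.5 equiv), Ph2O, 175 °C, 45 min, N2 sweep; precipitate with hexane, short silica column
Reagents that add atoms: dichlorodiphenylmethane, ClC(Cl)(c1ccccc1)c1ccccc1
Why: Catechol-selective ketalisation (double substitution on a gem-dichloride), in which only the vicinal 3',4'-diol can close a five-membered 1,3-benzodioxole, so the isolated 7-OH and the chelated 5-OH stay free, as is established for flavonoid catechols; no stereocentre is formed.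

**Step 2**
Reactants: 2 3',4'-O-(diphenylmethylene)luteolin
Product: 4 tetrabutylammonium 2-(2,2-diphenyl-1,3-benzodioxol-5-yl)-5-hydroxy-4-oxo-4H-chromen-7-yl sulfate, via pyridinium 7-sulfate 3 (not isolated)
Conditions: SO3·pyridine (1.3 equiv), DMF, 25 °C, 4 h; aq Bu4NOH to pH 7.5, extract into CH2Cl2
Reagents that add atoms: sulfur trioxide–pyridine complex, O=S(=O)([O-])[n+]1ccccc1; tetrabutylammonium hydroxide, CCCC[N+](CCCC)(CCCC)CCCC.[OH-]
Why: Phenol O-sulfation with an SO3–amine complex, in which the acidic, unhindered 7-OH reacts while the 5-OH, hydrogen-bonded to the C4 carbonyl, is inert to a small excess of reagent, and cation metathesis gives a salt soluble in organic solvents.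

**Step 3**
Reactants: 4 tetrabutylammonium 2-(2,2-diphenyl-1,3-benzodioxol-5-yl)-5-hydroxy-4-oxo-4H-chromen-7-yl sulfate
Product: 7 bis(tetrabutylammonium) 2-(2,2-diphenyl-1,3-benzodioxol-5-yl)-5-hydroxy-4-oxo-4H-chromene-6,7-diyl bis(sulfate), via aryloxy-λ3-iodane 5 (not isolated), via C6-sulfooxy dienone 6 (not isolated)
Conditions: PhIO (1.15 equiv), Bu4NHSO4 (1.3 equiv), 3 Å sieves, MeCN–CH2Cl2 1:1, −20 → 20 °C, dark, 2–6 h; Sephadex LH-20
Reagents that add atoms: tetrabutylammonium hydrogen sulfate, CCCC[N+](CCCC)(CCCC)CCCC.OS(=O)(=O)[O-]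
Why: Proposed new method: dehydrogenative C–H sulfooxylation of a phenol by ligand coupling at trivalent iodine, in which HSO4− depolymerises PhIO to PhI(OH)OSO3− (the sulfate analogue of Koser's reagent), the only free phenol (5-OH) exchanges onto iodine to give 5, and the iodine-bound sulfate passes to C6 as PhI leaves, C6 being the one open ortho carbon because C4a is quaternary, the para carbon C8 is out of reach of the bound ligand and the neighbouring 7-sulfate could only attack by a disfavoured 5-endo path, after which dienone 6 tautomerises to aromatic 7, which is electron-poorer than 4 and resists a second oxidation; the closest known reaction types are Koser α-sulfonyloxylation of enolisable ketones, Wessely ortho-acyloxylation of phenols, cyclic sulfate formation from alkenes with iodosylbenzene sulfate, and C6-selective iodination of chelated 5-hydroxy-7-alkoxyflavones.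

**Step 4**
Reactants: 7 bis(tetrabutylammonium) 2-(2,2-diphenyl-1,3-benzodioxol-5-yl)-5-hydroxy-4-oxo-4H-chromene-6,7-diyl bis(sulfate)
Product: 9 6-hydroxyluteolin 6,7-disulfate (target), via bis(tetrabutylammonium) salt 8 (not isolated)
Conditions: H2 (1 atm), 10% Pd/C, MeOH–THF 1:1, 23 °C, 8 h; filter; Dowex 50WX8 (H+ form), H2O, 0–4 °C; freeze-dry, store at −20 °C
Reagents that add atoms: none
Why: Hydrogenolysis of the two doubly benzylic C–O bonds of the ketal (benzyl-type deprotection) leaves aryl sulfate anions and the flavone C2=C3 bond untouched at 1 atm, and a cold strong-acid cation exchange swaps Bu4N+ for H+ faster than acid solvolysis of the sulfates can set in; no stereocentre is present.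

## Compound list

1 | luteolin, 2-(3,4-dihydroxyphenyl)-5,7-dihydroxy-4H-chromen-4-one | O=c1cc(-c2ccc(O)c(O)c2)oc2cc(O)cc(O)c12 | starting material
2 | 3',4'-O-(diphenylmethylene)luteolin, 2-(2,2-diphenyl-1,3-benzodioxol-5-yl)-5,7-dihydroxy-4H-chromen-4-one | O=c1cc(-c2ccc3OC(c4ccccc4)(c4ccccc4)Oc3c2)oc2cc(O)cc(O)c12 | intermediate
3 | pyridinium 2-(2,2-diphenyl-1,3-benzodioxol-5-yl)-5-hydroxy-4-oxo-4H-chromen-7-yl sulfate (not isolated) | O=c1cc(-c2ccc3OC(c4ccccc4)(c4ccccc4)Oc3c2)oc2cc(OS(=O)(=O)[O-])cc(O)c12.c1cc[nH+]cc1 | intermediate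
4 | tetrabutylammonium 2-(2,2-diphenyl-1,3-benzodioxol-5-yl)-5-hydroxy-4-oxo-4H-chromen-7-yl sulfate | O=c1cc(-c2ccc3OC(c4ccccc4)(c4ccccc4)Oc3c2)oc2cc(OS(=O)(=O)[O-])cc(O)c12.CCCC[N+](CCCC)(CCCC)CCCC | intermediate
5 | bis(tetrabutylammonium) salt of the 5-O-[phenyl(sulfonatooxy)-λ3-iodanyl] derivative of 4 (not isolated) | O=c1cc(-c2ccc3OC(c4ccccc4)(c4ccccc4)Oc3c2)oc2cc(OS(=O)(=O)[O-])cc(OI(c3ccccc3)OS(=O)(=O)[O-])c12.CCCC[N+](CCCC)(CCCC)CCCC.CCCC[N+](CCCC)(CCCC)CCCC | intermediate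
6 | bis(tetrabutylammonium) 2-(2,2-diphenyl-1,3-benzodioxol-5-yl)-4,5-dioxo-5,6-dihydro-4H-chromene-6,7-diyl bis(sulfate); C6 is a transient sp3 centre, racemic, erased on tautomerisation (not isolated) | O=C1C(OS(=O)(=O)[O-])C(OS(=O)(=O)[O-])=CC2=C1C(=O)C=C(O2)c1ccc2OC(c3ccccc3)(c3ccccc3)Oc2c1.CCCC[N+](CCCC)(CCCC)CCCC.CCCC[N+](CCCC)(CCCC)CCCC | intermediate
7 | bis(tetrabutylammonium) 2-(2,2-diphenyl-1,3-benzodioxol-5-yl)-5-hydroxy-4-oxo-4H-chromene-6,7-diyl bis(sulfate) | O=c1cc(-c2ccc3OC(c4ccccc4)(c4ccccc4)Oc3c2)oc2cc(OS(=O)(=O)[O-])c(OS(=O)(=O)[O-])c(O)c12.CCCC[N+](CCCC)(CCCC)CCCC.CCCC[N+](CCCC)(CCCC)CCCC | intermediate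
8 | bis(tetrabutylammonium) 2-(3,4-dihydroxyphenyl)-5-hydroxy-4-oxo-4H-chromene-6,7-diyl bis(sulfate) (not isolated) | O=c1cc(-c2ccc(O)c(O)c2)oc2cc(OS(=O)(=O)[O-])c(OS(=O)(=O)[O-])c(O)c12.CCCC[N+](CCCC)(CCCC)CCCC.CCCC[N+](CCCC)(CCCC)CCCC | intermediate
9 | 6-hydroxyluteolin 6,7-disulfate, achiral | O=c1cc(-c2ccc(O)c(O)c2)oc2cc(OS(=O)(=O)O)c(OS(=O)(=O)O)c(O)c12 | target

## Step count and risks

Total steps: 4. Longest linear sequence: 4.

**Step 3 (the new C6–H sulfooxylation).**
- Risks: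
  - external sulfate or water attacks the para carbon C8, which can lead to a 5,8-quinone;
  - the reaction stalls as a C6 phenyliodonium phenolate;
  - the 7-sulfate of a second molecule acts as the ligand and gives a diaryl sulfate.
- Fallback (known chemistry): it sets out from 4 and comes back at 7.
  - Electrophilic iodination ortho to the chelated 5-OH (BnMe3N·ICl2, CaCO3, CH2Cl2–MeOH, 23 °C) gives tetrabutylammonium 2-(2,2-diphenyl-1,3-benzodioxol-5-yl)-5-hydroxy-6-iodo-4-oxo-4H-chromen-7-yl sulfate F1.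
  - Ullmann-type hydroxylation (CuI 10 mol %, 8-hydroxyquinaldine, aq Bu4NOH, DMSO, 70–80 °C, argon, then neutralisation) gives tetrabutylammonium 2-(2,2-diphenyl-1,3-benzodioxol-5-yl)-5,6-dihydroxy-4-oxo-4H-chromen-7-yl sulfate F2.
  - The 6-OH of F2 is sulfated as in step 2 (SO3·pyridine, DMF, then Bu4NOH) to give 7; the chelated 5-OH again stays free.

**Step 4 (late hydrogenolysis and release of the acid form).**
- Risks:
  - traces of iodoarene from step 3 poison the Pd;
  - the ketal cleaves slowly on the bulky bis-salt;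
  - the crowded 6-sulfate is lost.
- Fallback: it sets out from 4 and comes back at 8. The hydrogenolysis is moved ahead of any iodine reagent, and ring B is carried as base-labile acetates.
  - H2, Pd/C, MeOH–THF gives tetrabutylammonium luteolin 7-sulfate F3.
  - Ac2O (2.2 equiv), pyridine, 0 °C gives tetrabutylammonium 3',4'-di-O-acetylluteolin 7-sulfate F4, with the 5-OH untouched.
  - The conditions of step 3 give bis(tetrabutylammonium) 3',4'-di-O-acetyl-6-hydroxyluteolin 6,7-bis(sulfate) F5.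
  - NH3 in MeOH, 0 °C, under argon gives 8, which goes through the cold resin exchange to 9.

**Step 2 (mono-sulfation and isolation of an ionic product).**
- Risks:
  - conversion is incomplete;
  - some 5-O-sulfation occurs;
  - material is lost on purification.
- Fallback: it sets out from 2 and comes back at 4, using a neutral, chromatographable masked sulfate.
  - Cl3CCH2OSO2Cl, Et3N, DMAP, THF, 0 °C gives 2-(2,2-diphenyl-1,3-benzodioxol-5-yl)-5-hydroxy-4-oxo-4H-chromen-7-yl 2,2,2-trichloroethyl sulfate F6, purified on silica.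
  - Reductive unmasking (Zn dust, HCO2NH4, MeOH, 23 °C) gives ammonium 2-(2,2-diphenyl-1,3-benzodioxol-5-yl)-5-hydroxy-4-oxo-4H-chromen-7-yl sulfate F7.
  - Aq Bu4NOH and CH2Cl2 extraction give 4.

## Further compounds

F1 | step 3 | tetrabutylammonium 2-(2,2-diphenyl-1,3-benzodioxol-5-yl)-5-hydroxy-6-iodo-4-oxo-4H-chromen-7-yl sulfate | O=c1cc(-c2ccc3OC(c4ccccc4)(c4ccccc4)Oc3c2)oc2cc(OS(=O)(=O)[O-])c(I)c(O)c12.CCCC[N+](CCCC)(CCCC)CCCC
F2 | step 3 | tetrabutylammonium 2-(2,2-diphenyl-1,3-benzodioxol-5-yl)-5,6-dihydroxy-4-oxo-4H-chromen-7-yl sulfate | O=c1cc(-c2ccc3OC(c4ccccc4)(c4ccccc4)Oc3c2)oc2cc(OS(=O)(=O)[O-])c(O)c(O)c12.CCCC[N+](CCCC)(CCCC)CCCC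
F3 | step 4 | tetrabutylammonium luteolin 7-sulfate | O=c1cc(-c2ccc(O)c(O)c2)oc2cc(OS(=O)(=O)[O-])cc(O)c12.CCCC[N+](CCCC)(CCCC)CCCC
F4 | step 4 | tetrabutylammonium 3',4'-di-O-acetylluteolin 7-sulfate | O=c1cc(-c2ccc(OC(C)=O)c(OC(C)=O)c2)oc2cc(OS(=O)(=O)[O-])cc(O)c12.CCCC[N+](CCCC)(CCCC)CCCC
F5 | step 4 | bis(tetrabutylammonium) 3',4'-di-O-acetyl-6-hydroxyluteolin 6,7-bis(sulfate) | O=c1cc(-c2ccc(OC(C)=O)c(OC(C)=O)c2)oc2cc(OS(=O)(=O)[O-])c(OS(=O)(=O)[O-])c(O)c12.CCCC[N+](CCCC)(CCCC)CCCC.CCCC[N+](CCCC)(CCCC)CCCC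
F6 | step 2 | 2-(2,2-diphenyl-1,3-benzodioxol-5-yl)-5-hydroxy-4-oxo-4H-chromen-7-yl 2,2,2-trichloroethyl sulfate | O=c1cc(-c2ccc3OC(c4ccccc4)(c4ccccc4)Oc3c2)oc2cc(OS(=O)(=O)OCC(Cl)(Cl)Cl)cc(O)c12
F7 | step 2 | ammonium 2-(2,2-diphenyl-1,3-benzodioxol-5-yl)-5-hydroxy-4-oxo-4H-chromen-7-yl sulfate | O=c1cc(-c2ccc3OC(c4ccccc4)(c4ccccc4)Oc3c2)oc2cc(OS(=O)(=O)[O-])cc(O)c12.[NH4+]
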